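We start with the easy step and count half-lives of substrate, the limiting reagent.

in all of them: gas phase 13 mM (held)

| run | substrate | remark | time |
|---|---|---|---|
| maple | 27 mM | the very flask that is asked about, followed so far |  |
| birch | 14 mM | run made earlier |  |
| flask | 27 mM |  | 3.0 h |

- maple (time / min: target / %, substrate / %): 6.00: 1.2, 77.5; 12.0: 6.0, 62.9; 30.0: 16.9, 33.3; 80.0: 30.4, 7.0
- birch (time / h: target / %, substrate / %): 0.250: 8.9, 68.2; 0.500: 18.2, 43.9; 1.33: 42.6, 12.8; 3.00: 52.2, 0

(standard deviation of a reading: 1 percentage point)

* how much target there is at 3.0 h, in percent of the substrate charged
* the change that raises the amount of target at 3.0 h, in percent of the substrate charged most ("none" if none brings more than 2 percentage points) (Wednesday's / Friday's / none)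
* amount of target at 3.0 h, in percent of the substrate charged, after Wednesday's

- Wednesday's: doubling the saturation concentration of gas phase, all else as stated
- Friday's: doubling the transfer coefficient of the gas phase, all else as stated

- the numbers in the tables scatter with a standard deviation of 1 percentage point
- at the start none of the gas phase is in solution

In the maple flask substrate stands at 33.3% after 30.0 min, so its half-life reads 18.9 min. In the birch flask, 43.9% after 0.500 h gives 25.3 min. The half-life is shorter in the richer maple flask than in birch, so we read part of the loss as going with a higher power of substrate than the gas route. The 3.0 h asked is about 9.52 maple half-lives of that length, so we take the question to be where the substrate went, not how long we wait.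

The maple ledger gives the share of substrate gone in each stretch that appears as target:

up to 6.00 min: 5.33%
up to 12.0 min: 32.9%
up to 30.0 min: 36.8%
up to 80.0 min: 51.3%

The first share is low, which we read as gas still entering the solution, and the later shares climb as substrate thins. The birch books close at 3.00 h:

substrate 0%, target 52.2%, lost elsewhere 47.8%

We therefore define the loss ratio per mM, the amount lost elsewhere for each amount of target, divided by the substrate charged:

0.0654 mM⁻¹

Taking the ratio to grow with the charge at this saturation, we reckon 1.77 for the maple flask, so we expect target near 36.2%. If the gas route goes with the saturation, Wednesday's halves the ratio and we expect 53.1%. Friday's quickens the gas's entry and leaves the saturation as it stands, so we expect it to help the early stretches and name Wednesday's.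

The forecast says 40%, above our figure, and Wednesday's with 47%, below ours, since doubling saturation “speeds the gas step against competing losses”.

The maple flask gives 37.2%. Wednesday's is best, adding 12 percentage points against 4.5 points for Friday's, and reaches 49.2%, below our figure.

    gas phase ⇌ dissolved gas, rate k1*(csat - [dissolved gas]) (kL = 0.0700 min⁻¹)
    substrate + dissolved gas → target (k = 1.60 M⁻¹ min⁻¹)
    substrate + target → side product (k = 0.130 M⁻¹ min⁻¹)
    2 substrate → homo dimer (k = 0.800 M⁻¹ min⁻¹)

The main reason for the shortfall in the maple flask is the joining of two substrate into homo dimer: with that step struck out, target at 3.00 h goes from 37.2% to 80.3%. The ratio counts that loss together with side product and the substrate remaining, and from the result, with 0.912% of substrate remaining, it reads 0.0624 mM⁻¹.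

For a neighbour flask charged with 11 mM, the loss ratio per mM gives 0.719, so target should be 58.2%. The computed result is 58.2%.

The runs were computed for an exercise.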